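How far does this flask get by 25 h, and how near saturation does its dissolved gas stand then?

| flask | substrate | gas phase | remark | time |
|---|---|---|---|---|
| spring | 20 mM | 5 mM (held) | run made earlier |  |
| summer | 82 mM | 5 mM (held) | run made earlier |  |
| flask | 41 mM | 5.0 mM (held) |  | 25 h |

| run | time / h | target / % | crystals / % |
|---|---|---|---|
| spring | 1.33 | 7.4 | 0 |
| spring | 2.00 | 17.3 | 3.1 |
| spring | 3.00 | 24.1 | 6.5 |
| spring | 5.00 | 43.7 | 18.6 |
| spring | 10.0 | 74.6 | 49.0 |
| spring | 15.0 | 86.9 | 70.4 |
| summer | 1.33 | 3.6 | 0.4 |
| summer | 2.00 | 5.6 | 0.7 |
| summer | 3.00 | 10.5 | 0.8 |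
| summer | 5.00 | 15.3 | 7.2 |
| summer | 10.0 | 30.6 | 20.2 |
| summer | 15.0 | 46.3 | 34.9 |

(standard deviation of a reading: 1 percentage point)

- the target and crystals together standing at 25 h, as a percentage of the substrate charged
- concentration of dissolved gas in solution at 25 h, in percent of saturation

- for target the crystals are counted in
- as a solid, counted per litre of solution: crystals
- at the start none of the gas phase is in solution

The reckoning here takes spent substrate to equal target, crystals counted in. At 10.0 h, the summer run was charged 4.10 times as much as the spring run but has spent 1.68 times as much, so a ceiling V on the rate is assumed, the uptake of gas into a solution empty of it.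

Let f be dissolved gas over saturation, S the substrate concentration and C its charge. Setting uptake V(1−f) equal to consumption VfS/K and dividing one rate by the other removes time and leaves f = K/(K+S). The rate is then VS/(K+S), which integrates to Vt = (C−S) + K ln(C/S).

The two runs at that time give, as readings, K = 10.1 mM, the half-fill substrate, at which dissolved gas stands at half of saturation, and V = 2.88 mM h⁻¹.

In this flask the curve leaves the charge at a slope of 2.31 mM h⁻¹ and reaches its knee, S = K, at 15.6 h. A pseudo-first-order tail follows, with time constant K/V = 3.51 h. At 25 h this leaves S = 1.59 mM, so 96.1% of the charge is spent and f = 86.4%.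

The forecast, seeing “gas transfer limiting at high substrate and reaction limiting at low substrate” with K about 15 mM, gives 92% (85% to 97%) and 84% (68% to 93%). Both lie below this reckoning.

The flask gives 87.6% and 89.1%, with over-reaction product at 11.2% of the charge and substrate at 1.28%.

    gas phase ⇌ dissolved gas, rate k1*(csat - [dissolved gas]) (kL = 0.0104 min⁻¹)
    substrate + dissolved gas → target (k = 1.37 M⁻¹ min⁻¹)
    crystals ⇌ target, rate k3*(cs3 - [target]) while solid is left; crystals form when [target] > cs3 (solubility = 0.770 mM, k = 0.00484 min⁻¹)
    target → over-reaction product (k = 5.66 × 10⁻⁴ min⁻¹)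

Put into f = K/(K+S), this flask's 0.526 mM of substrate gives 95.1% against 89.1%. A neighbour flask, the same flask read at 10 h, holds 17.6 mM of substrate, so f gives 36.4%, and its dissolved gas stands at 29.0% of saturation.

(The runs were generated by integration for substances that don't exist; scatter was added.)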